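**Assumptions.** Positions are given in halimane numbering: ring A = C1–C5 and C10, ring B = C5–C10, C18 = oxidised carbon on C4, C19 = methyl on C4, C17 on C8, C20 on C9, side chain C11–C16. LaLi3[(S)-binaphthoxide]3 is taken to give the (S)-epoxide from alkyl methyl ketones; if the sense is the reverse, the (R)-binaphthoxide complex is used and nothing else changes.

## Retrosynthetic overview

1. Target ⇐ Sharpless epoxidation of the 13E-allylic alcohol ⇐ selective reduction of the C15 enoate; C18 ester ⇐ oxidation of the neopentyl CH2OH that the cyclisation leaves on C4.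
2. Key disconnection: both rings, the 1(10)-alkene and all four ring stereocentres come from one cationic cascade of an acyclic (S)-2,2-disubstituted epoxide carrying a (2E,6Z,10Z)-trienoate.
3. Order of events in that cascade: ring A (C4–C5) closes first, ring B (C9–C10) second, then 1,2-H (C9→C8), 1,2-Me (C10→C9) and loss of H1. The two Z-alkenes give the cis relationship of H5 to the migrating methyl that this target needs.
4. Epoxide ⇐ methyl ketone (catalytic asymmetric Corey–Chaykovsky).
5. Chain ⇐ two Z-selective nickel-catalysed ring-openings of 5-methyl-2,3-dihydrofuran by Grignard reagents, then syn-carbocupration of methyl but-2-ynoate.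

## Route

Step 1
Reactants: 1 2-(3-chloropropyl)-2-methyl-1,3-dioxolane; 2 5-methyl-2,3-dihydrofuran
Product: 4 (3Z)-4-methyl-7-(2-methyl-1,3-dioxolan-2-yl)hept-3-en-1-ol, via Grignard reagent 3 (not isolated)
Conditions: Mg, THF, 60 °C; then 2, NiCl2(PPh3)2 (5 mol %), PhMe, 80 °C; H2O
Reagents that add atoms: none
Why: Nickel-catalysed Kumada-type coupling of a Grignard reagent with the C(sp2)–O bond of a cyclic enol ether (Wenkert coupling) goes with retention, so the alkyl group takes the place of the ring oxygen, cis to the CH2CH2O chain, and the trisubstituted alkene is formed Z.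

Step 2
Reactants: 4 (3Z)-4-methyl-7-(2-methyl-1,3-dioxolan-2-yl)hept-3-en-1-ol
Product: 5 2-[(4Z)-7-bromo-4-methylhept-4-en-1-yl]-2-methyl-1,3-dioxolane
Conditions: CBr4, PPh3, 2,6-lutidine, CH2Cl2, 0 °C
Reagents that add atoms: carbon tetrabromide, BrC(Br)(Br)Br
Why: Appel bromination is an SN2 displacement of the phosphonium-activated primary alcohol under buffered, near-neutral conditions, which leave the ketal and the Z-alkene untouched.

Step 3
Reactants: 5 2-[(4Z)-7-bromo-4-methylhept-4-en-1-yl]-2-methyl-1,3-dioxolane; 2 5-methyl-2,3-dihydrofuran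
Product: 7 (3Z,7Z)-4,8-dimethyl-11-(2-methyl-1,3-dioxolan-2-yl)undeca-3,7-dien-1-ol, via Grignard reagent 6 (not isolated)
Conditions: Mg, THF, 40 °C; then 2 (3 equiv), NiCl2(PPh3)2 (5 mol %), PhMe, 80 °C; H2O
Reagents that add atoms: none
Why: The same Wenkert-type nickel-catalysed enol-ether coupling with retention installs the second Z-trisubstituted alkene; the homoallylic Grignard reagent cannot scramble because its cyclopropylcarbinyl isomer would be a tertiary carbanion.

Step 4
Reactants: 7 (3Z,7Z)-4,8-dimethyl-11-(2-methyl-1,3-dioxolan-2-yl)undeca-3,7-dien-1-ol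
Product: 8 2-[(4Z,8Z)-11-bromo-4,8-dimethylundeca-4,8-dien-1-yl]-2-methyl-1,3-dioxolane
Conditions: CBr4, PPh3, 2,6-lutidine, CH2Cl2, 0 °C
Reagents that add atoms: carbon tetrabromide, BrC(Br)(Br)Br
Why: Appel bromination (SN2 at the primary carbon), as in step 2.

Step 5
Reactants: 8 2-[(4Z,8Z)-11-bromo-4,8-dimethylundeca-4,8-dien-1-yl]-2-methyl-1,3-dioxolane; 9 methyl but-2-ynoate
Product: 14 methyl (2E,6Z,10Z)-3,7,11-trimethyl-15-oxohexadeca-2,6,10-trienoate, via Grignard reagent 10 (not isolated), via alkylcopper 11 (not isolated), via alkenylcopper adduct 12 (not isolated), via ketal trienoate 13 (not isolated)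
Conditions: Mg, THF, 40 °C; CuBr·SMe2 (1.0 equiv), −40 °C; 9, −78 °C; then 2 M HCl, THF, −78 → 23 °C
Reagents that add atoms: water, O
Why: Syn-carbocupration (conjugate addition) of the alkylcopper to the ynoate at −78 °C puts the new chain cis to H, protonation of the alkenylcopper with retention gives the 2E-enoate, and the same aqueous acid hydrolyses the dioxolane to the methyl ketone.

Step 6
Reactants: 14 methyl (2E,6Z,10Z)-3,7,11-trimethyl-15-oxohexadeca-2,6,10-trienoate
Product: 15 methyl (2E,6Z,10Z)-3,7,11-trimethyl-14-[(2S)-2-methyloxiran-2-yl]tetradeca-2,6,10-trienoate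
Conditions: LaLi3[(S)-binaphthoxide]3 (5 mol %), (2,4,6-(MeO)3C6H2)3P=O (5 mol %), Me3S(O)I/NaH (1.2 equiv), MS 5 Å, THF, 23 °C
Reagents that add atoms: trimethylsulfoxonium iodide, C[S+](C)(C)=O.[I-]
Why: Catalytic asymmetric Corey–Chaykovsky epoxidation of a methyl ketone, in which the La/Li binaphthoxide binds ketone and ylide and tells methyl from the long chain, sets the (S)-quaternary epoxide carbon; the β,β-disubstituted enoate is too poor an acceptor to be cyclopropanated at 23 °C.

Step 7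
Reactants: 15 methyl (2E,6Z,10Z)-3,7,11-trimethyl-14-[(2S)-2-methyloxiran-2-yl]tetradeca-2,6,10-trienoate
Product: 16 methyl (2E)-5-[(1S,2R,4aR,5S)-5-(hydroxymethyl)-1,2,5-trimethyl-1,2,3,4,4a,5,6,7-octahydronaphthalen-1-yl]-3-methylpent-2-enoate
Conditions: MeAlCl2 (2.5 equiv), CH2Cl2 (0.005 M), −78 → −20 °C; Et3N, H2O
Reagents that add atoms: none
Why: Proposed new method: the Lewis acid opens the epoxide at its tertiary carbon with backside attack by the 5,10-alkene (inversion fixes C4), rings A then B close through chair transition states with the CH2O–Al group equatorial and, because both alkenes are Z, with a cis ring fusion and H9 anti to the C10 methyl; suprafacial 1,2-H (C9→C8) and 1,2-Me (C10→C9) shifts then set C8 and C9 and bring the charge to C10, next to the tethered aluminate, which lies on the face opposite H5 and can therefore only remove the syn hydrogen on C1, with irreversible loss of methane, so the 1(10)-alkene is not re-protonated and any collapse to the bridged C10–O ether stays reversible; the complexed enoate is too electron-poor to close a third ring; closest known types are MeAlCl2-promoted epoxy-polyene cyclisation, Lewis-acid 1,2-H/1,2-Me shift cascades of labdane-type C8 cations, and proton-scavenging terminations with methylaluminium chlorides.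

Step 8
Reactants: 16 methyl (2E)-5-[(1S,2R,4aR,5S)-5-(hydroxymethyl)-1,2,5-trimethyl-1,2,3,4,4a,5,6,7-octahydronaphthalen-1-yl]-3-methylpent-2-enoate
Product: 18 (1S,5S,6R,8aR)-5-[(3E)-5-methoxy-3-methyl-5-oxopent-3-en-1-yl]-1,5,6-trimethyl-1,2,3,5,6,7,8,8a-octahydronaphthalene-1-carboxylic acid, via aldehyde 17 (not isolated)
Conditions: Dess–Martin periodinane, pyridine, CH2Cl2, 0 °C; then NaClO2, NaH2PO4, 2-methyl-2-butene, t-BuOH/H2O, 0 → 23 °C
Reagents that add atoms: sodium chlorite, [Na+].[O-]Cl=O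
Why: Dess–Martin oxidation followed by Pinnick oxidation takes the neopentyl alcohol to the acid under buffered conditions that neither protonate the 1(10)-alkene nor touch the quaternary C4 or the allylic C5.

Step 9
Reactants: 18 (1S,5S,6R,8aR)-5-[(3E)-5-methoxy-3-methyl-5-oxopent-3-en-1-yl]-1,5,6-trimethyl-1,2,3,5,6,7,8,8a-octahydronaphthalene-1-carboxylic acid
Product: 19 methyl (1S,5S,6R,8aR)-5-[(3E)-5-methoxy-3-methyl-5-oxopent-3-en-1-yl]-1,5,6-trimethyl-1,2,3,5,6,7,8,8a-octahydronaphthalene-1-carboxylate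
Conditions: TMSCHN2, PhMe/MeOH, 0 °C
Reagents that add atoms: trimethylsilyldiazomethane, C[Si](C)(C)C=[N+]=[N-]
Why: Diazoalkane esterification is neutral and fast even for the hindered acid, so the acid has no chance to lactonise onto the 1(10)-alkene.

Step 10
Reactants: 19 methyl (1S,5S,6R,8aR)-5-[(3E)-5-methoxy-3-methyl-5-oxopent-3-en-1-yl]-1,5,6-trimethyl-1,2,3,5,6,7,8,8a-octahydronaphthalene-1-carboxylate
Product: 20 methyl (1S,5S,6R,8aR)-5-[(3E)-5-hydroxy-3-methylpent-3-en-1-yl]-1,5,6-trimethyl-1,2,3,5,6,7,8,8a-octahydronaphthalene-1-carboxylate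
Conditions: iBu2AlH (2.2 equiv), CH2Cl2, −78 °C; MeOH, aq. KNaC4H4O6
Reagents that add atoms: none
Why: 1,2-Reduction by iBu2AlH takes the unhindered conjugated ester to the E-allylic alcohol, while the C18 ester on the quaternary C4 is neopentyl-type hindered and survives at −78 °C.

Step 11
Reactants: 20 methyl (1S,5S,6R,8aR)-5-[(3E)-5-hydroxy-3-methylpent-3-en-1-yl]-1,5,6-trimethyl-1,2,3,5,6,7,8,8a-octahydronaphthalene-1-carboxylate
Product: 21 methyl (1S,5S,6R,8aR)-5-{2-[(2S,3S)-3-(hydroxymethyl)-2-methyloxiran-2-yl]ethyl}-1,5,6-trimethyl-1,2,3,5,6,7,8,8a-octahydronaphthalene-1-carboxylate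
Conditions: Ti(OiPr)4 (10 mol %), L-(+)-DIPT (12 mol %), t-BuOOH, MS 4 Å, CH2Cl2, −20 °C
Reagents that add atoms: tert-butyl hydroperoxide, CC(C)(C)OO
Why: Sharpless asymmetric epoxidation with the L-(+)-tartrate delivers oxygen to the face of the E-allylic alcohol that gives the (13S,14S)-epoxy alcohol (the sense that gives (2S,3S)-epoxygeraniol), the isolated 1(10)-alkene is inert because it is not an allylic alcohol, and any minor ring enantiomer from step 6 becomes a separable diastereomer.

## Compound list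

1 | 2-(3-chloropropyl)-2-methyl-1,3-dioxolane | CC1(CCCCl)OCCO1 | starting material
2 | 5-methyl-2,3-dihydrofuran | CC1=CCCO1 | starting material
3 | [3-(2-methyl-1,3-dioxolan-2-yl)propyl]magnesium chloride (formed in the flask) | CC1(CCC[Mg]Cl)OCCO1 | intermediate
4 | (3Z)-4-methyl-7-(2-methyl-1,3-dioxolan-2-yl)hept-3-en-1-ol | OCC/C=C(C)\CCCC1(C)OCCO1 | intermediate
5 | 2-[(4Z)-7-bromo-4-methylhept-4-en-1-yl]-2-methyl-1,3-dioxolane | BrCC/C=C(C)\CCCC1(C)OCCO1 | intermediate
6 | [(3Z)-4-methyl-7-(2-methyl-1,3-dioxolan-2-yl)hept-3-en-1-yl]magnesium bromide (formed in the flask) | Br[Mg]CC/C=C(C)\CCCC1(C)OCCO1 | intermediate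
7 | (3Z,7Z)-4,8-dimethyl-11-(2-methyl-1,3-dioxolan-2-yl)undeca-3,7-dien-1-ol | OCC/C=C(C)\CC/C=C(C)\CCCC1(C)OCCO1 | intermediate
8 | 2-[(4Z,8Z)-11-bromo-4,8-dimethylundeca-4,8-dien-1-yl]-2-methyl-1,3-dioxolane | BrCC/C=C(C)\CC/C=C(C)\CCCC1(C)OCCO1 | intermediate
9 | methyl but-2-ynoate | CC#CC(=O)OC | starting material
10 | [(3Z,7Z)-4,8-dimethyl-11-(2-methyl-1,3-dioxolan-2-yl)undeca-3,7-dien-1-yl]magnesium bromide (formed in the flask) | Br[Mg]CC/C=C(C)\CC/C=C(C)\CCCC1(C)OCCO1 | intermediate
11 | [(3Z,7Z)-4,8-dimethyl-11-(2-methyl-1,3-dioxolan-2-yl)undeca-3,7-dien-1-yl]copper (formed in the flask) | [Cu]CC/C=C(C)\CC/C=C(C)\CCCC1(C)OCCO1 | intermediate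
12 | methyl (2Z,6Z,10Z)-2-cuprio-3,7,11-trimethyl-14-(2-methyl-1,3-dioxolan-2-yl)tetradeca-2,6,10-trienoate (formed in the flask) | COC(=O)/C([Cu])=C(C)/CC/C=C(C)\CC/C=C(C)\CCCC1(C)OCCO1 | intermediate
13 | methyl (2E,6Z,10Z)-3,7,11-trimethyl-14-(2-methyl-1,3-dioxolan-2-yl)tetradeca-2,6,10-trienoate (formed in the flask) | COC(=O)/C=C(C)/CC/C=C(C)\CC/C=C(C)\CCCC1(C)OCCO1 | intermediate
14 | methyl (2E,6Z,10Z)-3,7,11-trimethyl-15-oxohexadeca-2,6,10-trienoate | COC(=O)/C=C(C)/CC/C=C(C)\CC/C=C(C)\CCCC(C)=O | intermediate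
15 | methyl (2E,6Z,10Z)-3,7,11-trimethyl-14-[(2S)-2-methyloxiran-2-yl]tetradeca-2,6,10-trienoate | C[C@]1(CCC/C(C)=C\CC/C(C)=C\CC/C(C)=C/C(=O)OC)CO1 | intermediate
16 | methyl (2E)-5-[(1S,2R,4aR,5S)-5-(hydroxymethyl)-1,2,5-trimethyl-1,2,3,4,4a,5,6,7-octahydronaphthalen-1-yl]-3-methylpent-2-enoate (C18 alcohol; H5 cis to the C8 and C9 methyls) | OC[C@@]1(C)CCC=C2[C@H]1CC[C@@H](C)[C@]2(C)CC/C(C)=C/C(=O)OC | intermediate
17 | methyl (2E)-5-[(1S,2R,4aR,5S)-5-formyl-1,2,5-trimethyl-1,2,3,4,4a,5,6,7-octahydronaphthalen-1-yl]-3-methylpent-2-enoate (formed in the flask) | O=C[C@@]1(C)CCC=C2[C@H]1CC[C@@H](C)[C@]2(C)CC/C(C)=C/C(=O)OC | intermediate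
18 | (1S,5S,6R,8aR)-5-[(3E)-5-methoxy-3-methyl-5-oxopent-3-en-1-yl]-1,5,6-trimethyl-1,2,3,5,6,7,8,8a-octahydronaphthalene-1-carboxylic acid | OC(=O)[C@@]1(C)CCC=C2[C@H]1CC[C@@H](C)[C@]2(C)CC/C(C)=C/C(=O)OC | intermediate
19 | methyl (1S,5S,6R,8aR)-5-[(3E)-5-methoxy-3-methyl-5-oxopent-3-en-1-yl]-1,5,6-trimethyl-1,2,3,5,6,7,8,8a-octahydronaphthalene-1-carboxylate | COC(=O)[C@@]1(C)CCC=C2[C@H]1CC[C@@H](C)[C@]2(C)CC/C(C)=C/C(=O)OC | intermediate
20 | methyl (1S,5S,6R,8aR)-5-[(3E)-5-hydroxy-3-methylpent-3-en-1-yl]-1,5,6-trimethyl-1,2,3,5,6,7,8,8a-octahydronaphthalene-1-carboxylate | COC(=O)[C@@]1(C)CCC=C2[C@H]1CC[C@@H](C)[C@]2(C)CC/C(C)=C/CO | intermediate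
21 | methyl (1S,5S,6R,8aR)-5-{2-[(2S,3S)-3-(hydroxymethyl)-2-methyloxiran-2-yl]ethyl}-1,5,6-trimethyl-1,2,3,5,6,7,8,8a-octahydronaphthalene-1-carboxylate (CNP0324371.1) | COC(=O)[C@@]1(C)CCC=C2[C@H]1CC[C@@H](C)[C@]2(C)CC[C@]1(C)O[C@H]1CO | target

## Step count and risks

Total step count: 11. Longest linear sequence: 11 steps (1 → 21; 2 and 9 are bought).

The three steps most likely to fail:

**Step 7 (cascade).** The cyclisation through two Z-alkenes may be less stereospecific than with E-alkenes, the shifts may stop early, and the final proton loss may give the tetrasubstituted 5(10)-alkene or the bridged C10–O–C18 ether instead of the 1(10)-alkene. The fallback sets out from 15 and comes back at 19, and replaces the kinetic proton loss by a lactone template. The cyclisation of 15 is run as in step 7 and the alcohol fraction, 16 together with its 5(10)-ene isomer methyl (2E)-5-[(1S,2R,5S)-5-(hydroxymethyl)-1,2,5-trimethyl-1,2,3,4,5,6,7,8-octahydronaphthalen-1-yl]-3-methylpent-2-enoate F1, is taken on without separating the double-bond isomers. Oxidation as in step 8 gives 18 together with the 5(10)-ene acid (1S,5S,6R)-5-[(3E)-5-methoxy-3-methyl-5-oxopent-3-en-1-yl]-1,5,6-trimethyl-1,2,3,4,5,6,7,8-octahydronaphthalene-1-carboxylic acid F2. TfOH (0.2 equiv) in CH2Cl2 at 0 °C then equilibrates both through the C10 cation, which the 1,3-diaxial carboxyl captures to give one compound, the gamma-lactone of the C4 carboxyl onto C10 with H5 trans to the lactone oxygen F3; here C5 is set under thermodynamic control (trans-decalin-type lactone). Saponification with KOH in aqueous MeOH followed by MeI, K2CO3 in DMF on the dicarboxylate gives the dimethyl ester carrying a free tertiary hydroxyl on C10 F4. Burgess reagent in benzene at 50 °C then eliminates syn, which is only possible towards C1 because H5 is anti to the hydroxyl, and gives 19.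

**Step 3 (second nickel coupling; step 1 is the same reaction on a simpler Grignard reagent).** Alkyl Grignard reagents with β-hydrogens can reduce the enol ether instead of coupling, and nickel hydrides may erode the Z geometry. The fallback sets out from 5 and comes back at 7, and builds the Z-alkene by alkyne carbometalation instead. Bromide 5 is alkylated with LiC≡CH·H2NCH2CH2NH2 in DMSO to the terminal alkyne 2-methyl-2-[(4Z)-4-methylnon-4-en-8-yn-1-yl]-1,3-dioxolane F5. Deprotonation with n-BuLi and opening of oxirane (BF3·OEt2, THF, −78 °C) gives the homopropargylic alcohol (7Z)-8-methyl-11-(2-methyl-1,3-dioxolan-2-yl)undec-7-en-3-yn-1-ol F6. Hydroxyl-directed syn-carbomagnesiation with MeMgBr and Fe(acac)3 (cat.) in THF places methyl on the distal alkyne carbon and, after protonation, gives the Z-homoallylic alcohol 7.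

**Step 6 (asymmetric epoxidation).** The enantiomeric excess for this long-chain methyl ketone may be lower than needed, and the sulfoxonium ylide could attack the enoate. The fallback sets out from 14 and comes back at 15, and uses a racemic epoxidation followed by resolution. Trimethylsulfonium iodide and n-BuLi in THF at 0 °C (the sulfonium ylide adds only 1,2 to the ketone) give the racemic epoxide methyl (2E,6Z,10Z)-3,7,11-trimethyl-14-(2-methyloxiran-2-yl)tetradeca-2,6,10-trienoate F7. Kinetic resolution by azidolysis with TMSN3 and the enantiomer of (salen)CrN3 that consumes the (R)-epoxide converts that half into the azido silyl ether methyl (2E,6Z,10Z,15R)-16-azido-3,7,11,15-tetramethyl-15-[(trimethylsilyl)oxy]hexadeca-2,6,10-trienoate F8, which is separated, and leaves (S)-epoxide 15 in at most 50 % yield.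

## Further compounds

F1 | step 7 | methyl (2E)-5-[(1S,2R,5S)-5-(hydroxymethyl)-1,2,5-trimethyl-1,2,3,4,5,6,7,8-octahydronaphthalen-1-yl]-3-methylpent-2-enoate | OC[C@@]1(C)CCCC2=C1CC[C@@H](C)[C@]2(C)CC/C(C)=C/C(=O)OC
F2 | step 7 | (1S,5S,6R)-5-[(3E)-5-methoxy-3-methyl-5-oxopent-3-en-1-yl]-1,5,6-trimethyl-1,2,3,4,5,6,7,8-octahydronaphthalene-1-carboxylic acid | OC(=O)[C@@]1(C)CCCC2=C1CC[C@@H](C)[C@]2(C)CC/C(C)=C/C(=O)OC
F3 | step 7 | gamma-lactone of the C4 carboxyl onto C10 (O–C10 cis to C18 and trans to H5) with the methyl (E)-enoate side chain | C[C@@]12CCC[C@@]3(OC1=O)[C@H]2CC[C@@H](C)[C@]3(C)CC/C(C)=C/C(=O)OC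
F4 | step 7 | dimethyl ester with tertiary hydroxyl on C10 (OH cis to the C4 ester and trans to H5) | COC(=O)[C@@]1(C)CCC[C@@]2(O)[C@H]1CC[C@@H](C)[C@]2(C)CC/C(C)=C/C(=O)OC
F5 | step 3 | 2-methyl-2-[(4Z)-4-methylnon-4-en-8-yn-1-yl]-1,3-dioxolane | C#CCC/C=C(C)\CCCC1(C)OCCO1
F6 | step 3 | (7Z)-8-methyl-11-(2-methyl-1,3-dioxolan-2-yl)undec-7-en-3-yn-1-ol | OCCC#CCC/C=C(C)\CCCC1(C)OCCO1
F7 | step 6 | methyl (2E,6Z,10Z)-3,7,11-trimethyl-14-(2-methyloxiran-2-yl)tetradeca-2,6,10-trienoate (racemate) | CC1(CCC/C(C)=C\CC/C(C)=C\CC/C(C)=C/C(=O)OC)CO1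
F8 | step 6 | methyl (2E,6Z,10Z,15R)-16-azido-3,7,11,15-tetramethyl-15-[(trimethylsilyl)oxy]hexadeca-2,6,10-trienoate | C[C@@](CCC/C(C)=C\CC/C(C)=C\CC/C(C)=C/C(=O)OC)(CN=[N+]=[N-])O[Si](C)(C)C
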